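**Retrosynthetic overview** (flavanone numbering: O1, C2, C3, C4, C4a, C5–C8, C8a; primed B ring)
1. The target, (2S)-5,7,2',4'-tetrahydroxy-6,5'-diprenylflavanone (22), comes from its tetra-MOM ether 21 by acetal cleavage in the last step.
2. The pyranone ring of 21 is cut at O1–C8a and C4–C4a, giving aryne 19 (from o-silylaryl triflate 13) and the (S)-β-hydroxy ester 18. Both bonds form in one fluoride-triggered aryne annulation that also joins the two halves.
3. Enabling feature: the A ring is a 2-prenylphloroglucinol in which C4a and C8a are adjacent and the C5 oxygen sits next to C4a. In the C4a≡C8a aryne this oxygen directs the C2 alkoxide to C8a and leaves the carbanion on C4a, where it acylates. The mirror plane through C6 and C8a of phenol 6 makes its two ortho positions equivalent.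
4. 13 comes from resorcinol (MOM, ortho-lithiation/prenylation, Ir C–H borylation/oxidation, carbamate-directed silylation, triflation). 18 comes from 5'-bromo-2',4'-dihydroxyacetophenone (MOM, Stille prenylation, Claisen condensation, asymmetric transfer hydrogenation, which sets C2 as S).
5. Ring order: both benzene rings are bought; the only ring formed is the heterocyclic C ring, in step 11.

Key step: step 11

Assumption: 1-(5-bromo-2,4-dihydroxyphenyl)ethan-1-one (14) is taken as a catalogue compound; otherwise it is one bromination step from 2',4'-dihydroxyacetophenone.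

**Step 1**
Reactants: 1 resorcinol
Product: 2 1,3-bis(methoxymethoxy)benzene
Conditions: NaH (2.4 equiv), DMF, 0 °C; MOMCl (2.4 equiv), 0 °C → rt
Reagents that add atoms: chloromethyl methyl ether (MOMCl), COCCl
Why: Williamson etherification of the bis-phenoxide should give the base-stable bis-MOM ether, whose two acetal oxygens direct the next metalation.

**Step 2**
Reactants: 2 1,3-bis(methoxymethoxy)benzene
Product: 4 1,3-bis(methoxymethoxy)-2-(3-methylbut-2-en-1-yl)benzene, via aryllithium 3 (not isolated)
Conditions: n-BuLi (1.1 equiv), THF, 0 °C → rt; CuBr·SMe2 (10 mol %), prenyl bromide (1.2 equiv), −20 °C → rt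
Reagents that add atoms: prenyl bromide (1-bromo-3-methylbut-2-ene), CC(C)=CCBr
Why: Directed ortho-metalation should occur at C2, the position flanked by both OMOM groups, and copper-catalysed SN2 alkylation of the aryllithium keeps the prenyl group linear.

**Step 3**
Reactants: 4 1,3-bis(methoxymethoxy)-2-(3-methylbut-2-en-1-yl)benzene
Product: 6 3,5-bis(methoxymethoxy)-4-(3-methylbut-2-en-1-yl)phenol, via aryl boronate 5 (not isolated)
Conditions: [Ir(OMe)(cod)]2 (1.5 mol %), dtbpy (3 mol %), B2pin2 (1.0 equiv), THF, 70 °C; then 30% H2O2, 1 M NaOH, THF, 0 °C → rt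
Reagents that add atoms: hydrogen peroxide, OO (the phenol oxygen); bis(pinacolato)diboron, CC1(C)OB(OC1(C)C)B1OC(C)(C)C(C)(C)O1 (its boron stays only in 5)
Why: Sterically governed iridium-catalysed C–H borylation should functionalise only C5, the one aromatic C–H without an ortho substituent, and alkaline peroxide oxidation of the C–B bond then gives the phenol without touching the unactivated trisubstituted olefin.

**Step 4**
Reactants: 6 3,5-bis(methoxymethoxy)-4-(3-methylbut-2-en-1-yl)phenol
Product: 7 3,5-bis(methoxymethoxy)-4-(3-methylbut-2-en-1-yl)phenyl N-isopropylcarbamate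
Conditions: i-PrNCO (1.5 equiv), Et3N (20 mol %), CH2Cl2, rt
Reagents that add atoms: isopropyl isocyanate, CC(C)N=C=O
Why: Base-catalysed addition of the phenol to the isocyanate (carbamoylation) installs a strong ortho-directing group that is later removed under mild base.

**Step 5**
Reactants: 7 3,5-bis(methoxymethoxy)-4-(3-methylbut-2-en-1-yl)phenyl N-isopropylcarbamate
Product: 11 3,5-bis(methoxymethoxy)-4-(3-methylbut-2-en-1-yl)-2-(trimethylsilyl)phenyl N-isopropylcarbamate, via N-silyl carbamate 8 (not isolated), via aryllithium 9 (not isolated), via N-silyl arylsilane 10 (not isolated)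
Conditions: TBSOTf (1.1 equiv), TMEDA (1.1 equiv), Et2O, 0 °C → rt; then TMEDA (2 equiv), n-BuLi (2 equiv), −78 °C; TMSCl (3 equiv), −78 °C → rt; sat. aq. NH4Cl work-up
Reagents that add atoms: chlorotrimethylsilane, C[Si](C)(C)Cl (tert-butyldimethylsilyl triflate, CC(C)(C)[Si](C)(C)OS(=O)(=O)C(F)(F)F, puts silicon only into 8–10)
Why: Directed ortho-metalation of the in situ N-silylated carbamate should lithiate one of the two equivalent C–H positions flanked by the carbamate and an OMOM group (the only aromatic hydrogens left), and TMSCl traps the aryllithium at −78 °C before an anionic Fries shift can occur.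

**Step 6**
Reactants: 11 3,5-bis(methoxymethoxy)-4-(3-methylbut-2-en-1-yl)-2-(trimethylsilyl)phenyl N-isopropylcarbamate
Product: 13 3,5-bis(methoxymethoxy)-4-(3-methylbut-2-en-1-yl)-2-(trimethylsilyl)phenyl trifluoromethanesulfonate, via silylphenol 12 (not isolated)
Conditions: DBU (1.5 equiv), Et2NH (1.2 equiv), MeCN, 40 °C; then PhNTf2 (1.5 equiv), rt
Reagents that add atoms: N-phenylbis(trifluoromethanesulfonimide), O=S(=O)(N(c1ccccc1)S(=O)(=O)C(F)(F)F)C(F)(F)F
Why: E1cB cleavage of the N–H carbamate should release the phenoxide and isopropyl isocyanate (scavenged by diethylamine as a urea), and O-triflation in the same pot gives the o-silylaryl triflate aryne precursor.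

**Step 7**
Reactants: 14 1-(5-bromo-2,4-dihydroxyphenyl)ethan-1-one
Product: 15 1-[5-bromo-2,4-bis(methoxymethoxy)phenyl]ethan-1-one
Conditions: K2CO3 (4 equiv), MOMCl (3 equiv), acetone, reflux
Reagents that add atoms: chloromethyl methyl ether (MOMCl), COCCl
Why: Williamson etherification with excess reagent and heat should protect both phenols, including the hydrogen-bonded 2-OH.

**Step 8**
Reactants: 15 1-[5-bromo-2,4-bis(methoxymethoxy)phenyl]ethan-1-one
Product: 16 1-[2,4-bis(methoxymethoxy)-5-(3-methylbut-2-en-1-yl)phenyl]ethan-1-one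
Conditions: tributyl(prenyl)stannane (1.3 equiv), Pd(PPh3)4 (5 mol %), DMF, 100 °C
Reagents that add atoms: tributyl(3-methylbut-2-en-1-yl)stannane, CCCC[Sn](CCCC)(CCCC)CC=C(C)C
Why: Stille coupling of the aryl bromide with the allylic stannane should couple at the unsubstituted allyl terminus and give the linear prenyl arene, and the stannane is inert towards the ketone.

**Step 9**
Reactants: 16 1-[2,4-bis(methoxymethoxy)-5-(3-methylbut-2-en-1-yl)phenyl]ethan-1-one
Product: 17 methyl 3-[2,4-bis(methoxymethoxy)-5-(3-methylbut-2-en-1-yl)phenyl]-3-oxopropanoate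
Conditions: NaH (2.5 equiv), dimethyl carbonate (5 equiv), THF, reflux; AcOH quench
Reagents that add atoms: dimethyl carbonate, COC(=O)OC
Why: Crossed Claisen condensation of the methyl ketone enolate with the non-enolisable carbonate is driven to completion by deprotonation of the β-keto ester formed.

**Step 10**
Reactants: 17 methyl 3-[2,4-bis(methoxymethoxy)-5-(3-methylbut-2-en-1-yl)phenyl]-3-oxopropanoate
Product: 18 methyl (3S)-3-[2,4-bis(methoxymethoxy)-5-(3-methylbut-2-en-1-yl)phenyl]-3-hydroxypropanoate
Conditions: RuCl[(S,S)-TsDPEN](p-cymene) (1 mol %), HCO2H/Et3N (5:2), 40 °C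
Reagents that add atoms: none
Why: Noyori-type asymmetric transfer hydrogenation of the aryl ketone should deliver hydride to the Re face with the (S,S)-catalyst (aryl ring in the CH/π position, the sense established for aryl ketones and benzoylacetates), setting the future C2 as S without touching the olefin or the acetals.

**Step 11**
Reactants: 13 3,5-bis(methoxymethoxy)-4-(3-methylbut-2-en-1-yl)-2-(trimethylsilyl)phenyl trifluoromethanesulfonate; 18 methyl (3S)-3-[2,4-bis(methoxymethoxy)-5-(3-methylbut-2-en-1-yl)phenyl]-3-hydroxypropanoate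
Product: 21 (2S)-2-[2,4-bis(methoxymethoxy)-5-(3-methylbut-2-en-1-yl)phenyl]-5,7-bis(methoxymethoxy)-6-(3-methylbut-2-en-1-yl)-2,3-dihydro-4H-chromen-4-one, via aryne 19 (not isolated), via cesium aryl anion 20 (not isolated)
Conditions: CsF (3 equiv), powdered 4 Å MS, THF (0.05 M), 65 °C; 13 (1.3 equiv) added slowly
Reagents that add atoms: none
Why: Proposed new method: fluoride removes the TMS group of 13 and triflate leaves to give aryne 19, the fluoride-activated secondary hydroxyl of 18 adds through oxygen to C8a, and the aryl anion 20 so formed at C4a attacks its own methyl ester and expels methoxide before it can be protonated in the aprotic medium. The closest known reaction type is the fluoride-induced annulation of arynes with salicylate esters to xanthones (heteroatom addition then intramolecular acyl capture), extended here from a phenoxide and an aryl ester to a secondary benzylic alkoxide and an enolisable aliphatic ester. The one ring closed is the dihydropyranone ring, in a formal [4+2] annulation in which the intermolecular O1–C8a arylation is followed by 6-exo-trig acyl substitution at C4. No stereocenter is created: C2 comes from 18 with retention because its C–O bond is never broken, and forming the aryl ether before the ketone avoids a free β-oxido ketone that could scramble C2 by retro-aldol cleavage. The step needs regioselective oxygen attack at C8a, which the C5 OMOM group next to C4a secures by inductive polarisation of the aryne (the carbanion develops ortho to oxygen), while the mirror plane of the parent phenol of 13 means only this one aryne can form. It also needs acylation to outrun protonation and the product to resist base-induced ring opening at C2, for which dry THF, sieves that take up the methanol released and the fluoride/bifluoride buffer are relied on.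

**Step 12**
Reactants: 21 (2S)-2-[2,4-bis(methoxymethoxy)-5-(3-methylbut-2-en-1-yl)phenyl]-5,7-bis(methoxymethoxy)-6-(3-methylbut-2-en-1-yl)-2,3-dihydro-4H-chromen-4-one
Product: 22 (2S)-2-[2,4-dihydroxy-5-(3-methylbut-2-en-1-yl)phenyl]-5,7-dihydroxy-6-(3-methylbut-2-en-1-yl)-2,3-dihydro-4H-chromen-4-one (CNP0320454.1)
Conditions: 3 M aq. HCl/MeOH (1:5), THF co-solvent, rt → 40 °C, monitored; NaHCO3 to pH 6
Reagents that add atoms: none
Why: Acid-catalysed solvolysis of the four aryl MOM acetals (the 5-OMOM peri to the carbonyl first) should free the phenols under dilute, mild conditions that are expected to leave the C2 configuration and both prenyl groups intact.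

**Compound list**
1 | resorcinol (benzene-1,3-diol) | Oc1cccc(O)c1 | starting material
2 | 1,3-bis(methoxymethoxy)benzene | COCOc1cccc(OCOC)c1 | intermediate
3 | [2,6-bis(methoxymethoxy)phenyl]lithium | [Li]c1c(OCOC)cccc1OCOC | intermediate
4 | 1,3-bis(methoxymethoxy)-2-(3-methylbut-2-en-1-yl)benzene | COCOc1cccc(OCOC)c1CC=C(C)C | intermediate
5 | 2-[3,5-bis(methoxymethoxy)-4-(3-methylbut-2-en-1-yl)phenyl]-4,4,5,5-tetramethyl-1,3,2-dioxaborolane | COCOc1cc(B2OC(C)(C)C(C)(C)O2)cc(OCOC)c1CC=C(C)C | intermediate
6 | 3,5-bis(methoxymethoxy)-4-(3-methylbut-2-en-1-yl)phenol | COCOc1cc(O)cc(OCOC)c1CC=C(C)C | intermediate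
7 | 3,5-bis(methoxymethoxy)-4-(3-methylbut-2-en-1-yl)phenyl N-isopropylcarbamate | COCOc1cc(OC(=O)NC(C)C)cc(OCOC)c1CC=C(C)C | intermediate
8 | 3,5-bis(methoxymethoxy)-4-(3-methylbut-2-en-1-yl)phenyl N-(tert-butyldimethylsilyl)-N-isopropylcarbamate | COCOc1cc(OC(=O)N(C(C)C)[Si](C)(C)C(C)(C)C)cc(OCOC)c1CC=C(C)C | intermediate
9 | 2-lithio derivative of 8 (lithium at the ring carbon between the carbamate and an OMOM group) | COCOc1cc(OC(=O)N(C(C)C)[Si](C)(C)C(C)(C)C)c([Li])c(OCOC)c1CC=C(C)C | intermediate
10 | 3,5-bis(methoxymethoxy)-4-(3-methylbut-2-en-1-yl)-2-(trimethylsilyl)phenyl N-(tert-butyldimethylsilyl)-N-isopropylcarbamate | COCOc1cc(OC(=O)N(C(C)C)[Si](C)(C)C(C)(C)C)c([Si](C)(C)C)c(OCOC)c1CC=C(C)C | intermediate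
11 | 3,5-bis(methoxymethoxy)-4-(3-methylbut-2-en-1-yl)-2-(trimethylsilyl)phenyl N-isopropylcarbamate | COCOc1cc(OC(=O)NC(C)C)c([Si](C)(C)C)c(OCOC)c1CC=C(C)C | intermediate
12 | 3,5-bis(methoxymethoxy)-4-(3-methylbut-2-en-1-yl)-2-(trimethylsilyl)phenol | COCOc1cc(O)c([Si](C)(C)C)c(OCOC)c1CC=C(C)C | intermediate
13 | 3,5-bis(methoxymethoxy)-4-(3-methylbut-2-en-1-yl)-2-(trimethylsilyl)phenyl trifluoromethanesulfonate | COCOc1cc(OS(=O)(=O)C(F)(F)F)c([Si](C)(C)C)c(OCOC)c1CC=C(C)C | intermediate
14 | 1-(5-bromo-2,4-dihydroxyphenyl)ethan-1-one | CC(=O)c1cc(Br)c(O)cc1O | starting material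
15 | 1-[5-bromo-2,4-bis(methoxymethoxy)phenyl]ethan-1-one | CC(=O)c1cc(Br)c(OCOC)cc1OCOC | intermediate
16 | 1-[2,4-bis(methoxymethoxy)-5-(3-methylbut-2-en-1-yl)phenyl]ethan-1-one | CC(=O)c1cc(CC=C(C)C)c(OCOC)cc1OCOC | intermediate
17 | methyl 3-[2,4-bis(methoxymethoxy)-5-(3-methylbut-2-en-1-yl)phenyl]-3-oxopropanoate | COC(=O)CC(=O)c1cc(CC=C(C)C)c(OCOC)cc1OCOC | intermediate
18 | methyl (3S)-3-[2,4-bis(methoxymethoxy)-5-(3-methylbut-2-en-1-yl)phenyl]-3-hydroxypropanoate | CC(C)=CCc1cc([C@@H](O)CC(=O)OC)c(OCOC)cc1OCOC | intermediate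
19 | 3,5-bis(methoxymethoxy)-4-(3-methylbut-2-en-1-yl)-1,2-didehydrobenzene (aryne) | COCOC1=CC#CC(OCOC)=C1CC=C(C)C | intermediate
20 | cesium 2-{(1S)-1-[2,4-bis(methoxymethoxy)-5-(3-methylbut-2-en-1-yl)phenyl]-3-methoxy-3-oxopropoxy}-4,6-bis(methoxymethoxy)-5-(3-methylbut-2-en-1-yl)benzen-1-ide (the carbanion sits between the new ether oxygen and an OMOM group) | CC(C)=CCc1cc([C@@H](Oc2cc(OCOC)c(CC=C(C)C)c(OCOC)[c-]2)CC(=O)OC)c(OCOC)cc1OCOC.[Cs+] | intermediate
21 | (2S)-2-[2,4-bis(methoxymethoxy)-5-(3-methylbut-2-en-1-yl)phenyl]-5,7-bis(methoxymethoxy)-6-(3-methylbut-2-en-1-yl)-2,3-dihydro-4H-chromen-4-one | CC(C)=CCc1cc([C@@H]2CC(=O)c3c(cc(OCOC)c(CC=C(C)C)c3OCOC)O2)c(OCOC)cc1OCOC | intermediate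
22 | (2S)-2-[2,4-dihydroxy-5-(3-methylbut-2-en-1-yl)phenyl]-5,7-dihydroxy-6-(3-methylbut-2-en-1-yl)-2,3-dihydro-4H-chromen-4-one (CNP0320454.1) | CC(C)=CCc1cc([C@@H]2CC(=O)c3c(cc(O)c(CC=C(C)C)c3O)O2)c(O)cc1O | target

**Step count**
Total steps: 12. Longest linear sequence: 8 steps (steps 1–6, 11, 12); the second branch (steps 7–10) joins at step 11.

**Steps most likely to fail**

Step 11 (Proposed new method). The aryl anion may be protonated before it reaches the ester, which would leave an open-chain aryl ether. The hydroxy ester may also undergo β-elimination, and the basic medium may open and reclose the product ring at C2, eroding the enantiopurity. The fallback uses known chemistry and sets out from 18 and 13.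
- Mesylation of 18 (MsCl, Et3N, CH2Cl2, 0 °C) would give the mesylate methyl (3S)-3-[2,4-bis(methoxymethoxy)-5-(3-methylbut-2-en-1-yl)phenyl]-3-(methylsulfonyloxy)propanoate F1.
- DBU in the same flask would eliminate it to methyl (E)-3-[2,4-bis(methoxymethoxy)-5-(3-methylbut-2-en-1-yl)phenyl]prop-2-enoate F2.
- Saponification (LiOH, THF/H2O) would give (E)-3-[2,4-bis(methoxymethoxy)-5-(3-methylbut-2-en-1-yl)phenyl]prop-2-enoic acid F3.
- F3 and 13 would then be combined under the established fluoride-induced insertion of arynes into the C–O bond of carboxylic acids (CsF, THF, sealed tube, 100–125 °C). The carboxylate adds at C8a and the aryl anion at C4a takes the acyl group, giving the 2'-hydroxychalcone (E)-1-[2-hydroxy-4,6-bis(methoxymethoxy)-5-(3-methylbut-2-en-1-yl)phenyl]-3-[2,4-bis(methoxymethoxy)-5-(3-methylbut-2-en-1-yl)phenyl]prop-2-en-1-one F4.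
- F4 would close by oxa-Michael addition (completed with NaOAc, EtOH, reflux if needed) to the racemic flavanone rac-2-[2,4-bis(methoxymethoxy)-5-(3-methylbut-2-en-1-yl)phenyl]-5,7-bis(methoxymethoxy)-6-(3-methylbut-2-en-1-yl)-2,3-dihydro-4H-chromen-4-one F5.
- Preparative HPLC on a chiral stationary phase would then deliver the (S)-enantiomer, which is 21, where the route is rejoined.

Step 12. Under Brønsted acid a prenyl group may cyclise onto its neighbouring freed phenol (chroman formation). Once the 2'- and 4'-hydroxyls are free, the C2–O1 bond may also open through a B-ring quinone methide and reclose with loss of configuration. The fallback sets out from 21 and avoids protic acid.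
- TMSOTf and 2,2'-bipyridyl (CH2Cl2/MeCN, 0 °C) would convert the four aryl MOM ethers, through bipyridinium intermediates, into the silyl ether (2S)-2-[2,4-bis(trimethylsilyloxy)-5-(3-methylbut-2-en-1-yl)phenyl]-5,7-bis(trimethylsilyloxy)-6-(3-methylbut-2-en-1-yl)-2,3-dihydro-4H-chromen-4-one F6.
- Neutral hydrolysis (H2O/THF, rt) would then give 22.

Step 3. Iridium hydride or pinacolborane may hydroborate the prenyl olefin, or borylate it at an allylic or vinylic position, in competition with the arene C–H bond. The fallback sets out from 2 and introduces the olefin only after the phenol oxygen is in place.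
- The same borylation/oxidation on olefin-free 2 would give, via the boronate 2-[3,5-bis(methoxymethoxy)phenyl]-4,4,5,5-tetramethyl-1,3,2-dioxaborolane F7, the phenol 3,5-bis(methoxymethoxy)phenol F8.
- Silylation (TIPSCl, imidazole, DMF) would give [3,5-bis(methoxymethoxy)phenoxy]triisopropylsilane F9.
- n-BuLi (THF, 0 °C) should lithiate between the two OMOM groups, because the bulky silyl ether does not direct, to give [2,6-bis(methoxymethoxy)-4-(triisopropylsilyloxy)phenyl]lithium F10.
- Copper-catalysed alkylation with prenyl bromide would give [3,5-bis(methoxymethoxy)-4-(3-methylbut-2-en-1-yl)phenoxy]triisopropylsilane F11.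
- TBAF (THF, 0 °C) would then release 6, where the route is rejoined.

**Further compounds**
F1 | step 11 | methyl (3S)-3-[2,4-bis(methoxymethoxy)-5-(3-methylbut-2-en-1-yl)phenyl]-3-(methylsulfonyloxy)propanoate | CC(C)=CCc1cc([C@@H](OS(C)(=O)=O)CC(=O)OC)c(OCOC)cc1OCOC
F2 | step 11 | methyl (E)-3-[2,4-bis(methoxymethoxy)-5-(3-methylbut-2-en-1-yl)phenyl]prop-2-enoate | COC(=O)/C=C/c1cc(CC=C(C)C)c(OCOC)cc1OCOC
F3 | step 11 | (E)-3-[2,4-bis(methoxymethoxy)-5-(3-methylbut-2-en-1-yl)phenyl]prop-2-enoic acid | OC(=O)/C=C/c1cc(CC=C(C)C)c(OCOC)cc1OCOC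
F4 | step 11 | (E)-1-[2-hydroxy-4,6-bis(methoxymethoxy)-5-(3-methylbut-2-en-1-yl)phenyl]-3-[2,4-bis(methoxymethoxy)-5-(3-methylbut-2-en-1-yl)phenyl]prop-2-en-1-one | CC(C)=CCc1cc(/C=C/C(=O)c2c(O)cc(OCOC)c(CC=C(C)C)c2OCOC)c(OCOC)cc1OCOC
F5 | step 11 | rac-2-[2,4-bis(methoxymethoxy)-5-(3-methylbut-2-en-1-yl)phenyl]-5,7-bis(methoxymethoxy)-6-(3-methylbut-2-en-1-yl)-2,3-dihydro-4H-chromen-4-one | CC(C)=CCc1cc(C2CC(=O)c3c(cc(OCOC)c(CC=C(C)C)c3OCOC)O2)c(OCOC)cc1OCOC
F6 | step 12 | (2S)-2-[2,4-bis(trimethylsilyloxy)-5-(3-methylbut-2-en-1-yl)phenyl]-5,7-bis(trimethylsilyloxy)-6-(3-methylbut-2-en-1-yl)-2,3-dihydro-4H-chromen-4-one | CC(C)=CCc1cc([C@@H]2CC(=O)c3c(cc(O[Si](C)(C)C)c(CC=C(C)C)c3O[Si](C)(C)C)O2)c(O[Si](C)(C)C)cc1O[Si](C)(C)C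
F7 | step 3 | 2-[3,5-bis(methoxymethoxy)phenyl]-4,4,5,5-tetramethyl-1,3,2-dioxaborolane | COCOc1cc(OCOC)cc(B2OC(C)(C)C(C)(C)O2)c1
F8 | step 3 | 3,5-bis(methoxymethoxy)phenol | COCOc1cc(O)cc(OCOC)c1
F9 | step 3 | [3,5-bis(methoxymethoxy)phenoxy]triisopropylsilane | COCOc1cc(OCOC)cc(O[Si](C(C)C)(C(C)C)C(C)C)c1
F10 | step 3 | [2,6-bis(methoxymethoxy)-4-(triisopropylsilyloxy)phenyl]lithium | [Li]c1c(OCOC)cc(O[Si](C(C)C)(C(C)C)C(C)C)cc1OCOC
F11 | step 3 | [3,5-bis(methoxymethoxy)-4-(3-methylbut-2-en-1-yl)phenoxy]triisopropylsilane | COCOc1cc(O[Si](C(C)C)(C(C)C)C(C)C)cc(OCOC)c1CC=C(C)C
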